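(All runs were generated by integration for an exercise, and the scatter is random.)

At 210 h, the last reading of each run, I wanted to know where blue stood, a flask with the charge of green but less free catalyst.

| flask | starting material | free catalyst | time |
|---|---|---|---|
| violet | 0.0500 M | 2.50 × 10⁻⁴ M |  |
| green | 0.0500 M | 1.30 × 10⁻⁴ M |  |
| grey | 0.150 M | 2.50 × 10⁻⁴ M |  |
| blue | 0.0500 M | 7.20 × 10⁻⁵ M | 210 h |

- violet run (time / h: [product] / M): 42: 0.01343; 84: 0.02318; 130: 0.03022; 170: 0.03486; 210: 0.03841
- green run (time / h: [product] / M): 42: 0.00975; 84: 0.01713; 130: 0.02397; 170: 0.02846; 210: 0.03202
- grey run (time / h: [product] / M): 42: 0.03819; 84: 0.06557; 130: 0.08731; 170: 0.10168; 210: 0.11253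

(scatter of a reading: 2 × 10⁻⁴ M)

- Overall: starting material -> product, with free catalyst as catalyst.
- Constant volume, constant temperature.
- A reading of a species includes what of it is bound.
- An order is taken over about fifteen percent of the charge, up and down.

1. apparent order in [free catalyst] of the starting rate, round the charge of the violet run (the rate where two percent of its starting material have turned into product)
2. apparent order in [starting material] of the starting rate, round the charge of the violet run (the rate where two percent of its starting material have turned into product) (one fixed amount of product, the same in the runs compared)
3. product in the blue run at 210 h, as a share of the starting material charged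

My measure was the depth, the natural log of one over the fraction of starting material left. With 3.00 times the charge, grey reached a depth of 1.39 against 1.46 in violet, so the runs were close to pseudo-first-order in starting material. Depth at the same hour could therefore stand for the speed of these flasks.

Green and violet share a charge of starting material, and from green to violet the catalyst rose 1.92-fold while the depth at 210 h rose from 1.02 by a factor of 1.43. I defined the catalyst exponent as the log of the depth ratio over the log of the catalyst ratio, for two flasks of equal charge read at the same hour; it came to 0.546. Catalyst working wholly as charged gives an exponent of 1, and catalyst held mostly as a dimer gives 0.5, so this reading lay nearer the lower end.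

Blue looks nearly like green, but it holds 0.554 of green's catalyst. Raising that ratio to the exponent and multiplying green's depth by the result gave me a depth of 0.741 for blue, which is a product fraction of 0.523. So I put blue lower than green's 0.640, because its depth was 0.726 of green's at the same hour.

The forecast gave 0.54 (0.48 to 0.62) for the catalyst order, 0.96 (0.9 to 1) for the starting-material order and 52% (48.5% to 55%) for blue, reading “a monomer–dimer resting state, nearly half order”. Its order was local to violet's charge, whereas my exponent spanned green to violet.

    2 free catalyst ⇌ catalyst dimer, settled at all times (3.100 × 10⁵ L mol⁻¹)
    free catalyst + starting material → product + free catalyst (374.4 L mol⁻¹ h⁻¹)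
    free catalyst + product ⇌ catalyst-product complex, settled at all times (34.30 L mol⁻¹)

Round violet's charge the orders came to 0.52 in free catalyst and 1.0 in starting material. Blue gave 53.1%, and its depth of 0.757 makes the exponent from green to blue 0.510. At 210 h the catalyst-product complex stood at about 0.910 of free catalyst in blue and 1.10 in green. Carried from violet to green, the exponent turned violet's 97.8 h to a product fraction of 0.5 into 140 h, and green took 139 h.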